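**Plan**

- Retrosynthesis: the CH2OH on C3 goes back to a carboxylic acid, and the ArCH2 on C4 to an aryl carbinol tied to that acid as a γ-lactone. Cutting the carbinol–aryl bond leaves an aldehyde acid masked as a menthyl acetal lactone.
- Enabling feature: in the oxolane ring C3 and C4 are cis and each carries one exocyclic carbon, so these four carbons are the carbons of a butenolide. C2–O1–C5, with the aryl on C2, can then be removed as one three-atom carbonyl ylide, ArCH=O(+)–CH2(−), by breaking C2–C3 and C4–C5 together.
- Forward: the aldehyde gives the silylmethyl chloro ether, and furfural with (+)-menthol gives the (5S)-menthyloxyfuranone. Their [3+2] union closes the oxolane, the only ring of the target, cis-fused to the lactone. The lactone is then taken apart by acetal hydrolysis, aryl Grignard addition with relactonisation, benzylic hydrogenolysis and acid reduction.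
- Stereochemistry: the (S)-acetal carbon, secured by crystallisation with (+)-menthol, sends the ylide to the opposite face and fixes C3 and C4 absolutely. The concerted addition makes them cis, and the exo aryl makes C2 trans to C3. The acetal and carbinol centres are erased later.

Key step: step 5

Remark on the chemistry: the anomeric carbon of 11 and the carbinol carbon formed in step 8 are carried as epimer mixtures, because both centres are removed before the target is reached.

**Route**

Step 1
Reactants: 1 3,4,5-trimethoxybenzaldehyde; 2 (trimethylsilyl)methanol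
Product: 3 3,4,5-trimethoxybenzaldehyde bis[(trimethylsilyl)methyl] acetal
Conditions: 2 (2.5 equiv), p-TsOH (cat.), cyclohexane, reflux, azeotropic water removal
Reagents that add atoms: none
Why: Acid-catalysed acetalisation driven by water removal should proceed normally with this primary, acid-stable silyl alcohol, and no stereocentre is formed.

Step 2
Reactants: 3 3,4,5-trimethoxybenzaldehyde bis[(trimethylsilyl)methyl] acetal
Product: 4 chloro(3,4,5-trimethoxyphenyl)methyl (trimethylsilyl)methyl ether (racemic, used crude)
Conditions: AcCl (1.2 equiv), SOCl2 (cat.), CH2Cl2, 0 °C to rt; volatiles removed in vacuo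
Reagents that add atoms: acetyl chloride, CC(Cl)=O
Why: Acyl chloride cleavage of an acetal (the classical α-chloro ether synthesis) acylates one acetal oxygen, and chloride captures the aryl-stabilised oxocarbenium ion; the racemic centre is of no consequence because it becomes the planar ylide carbon.

Step 3
Reactants: 5 furfural
Product: 6 5-hydroxyfuran-2(5H)-one (racemic)
Conditions: O2, hν (visible), rose bengal (cat.), MeOH, rt
Reagents that add atoms: dioxygen, O=O
Why: Dye-sensitised singlet-oxygen [4+2] photo-oxygenation of the furan gives an endoperoxide whose methanolysis expels the formyl carbon and leaves the γ-hydroxybutenolide.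

Step 4
Reactants: 6 5-hydroxyfuran-2(5H)-one; 7 (+)-menthol
Product: 8 (5S)-5-{[(1S,2R,5S)-5-methyl-2-(propan-2-yl)cyclohexyl]oxy}furan-2(5H)-one
Conditions: 7 (1.1 equiv), camphorsulfonic acid (cat.), toluene, reflux, azeotropic water removal; crystallisation from petroleum ether, mother liquor re-equilibrated with acid and recrystallised
Reagents that add atoms: none
Why: Acid-catalysed acetalisation of the pseudo acid gives both C5 epimers, and the (5S) epimer of the (+)-menthyl series is the crystalline one, so crystallisation with acid-mediated epimerisation of the liquors (crystallisation-induced asymmetric transformation) sets C5.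

Step 5
Reactants: 4 chloro(3,4,5-trimethoxyphenyl)methyl (trimethylsilyl)methyl ether; 8 (5S)-5-menthyloxyfuran-2(5H)-one
Product: 10 (1S,4S,5R,8S)-4-{[(1S,2R,5S)-5-methyl-2-(propan-2-yl)cyclohexyl]oxy}-8-(3,4,5-trimethoxyphenyl)-3,7-dioxabicyclo[3.3.0]octan-2-one, via carbonyl ylide 9 (not isolated)
Conditions: CsF (3 equiv, dried), MeCN, rt, slow addition of 4 (2 equiv) to 8
Reagents that add atoms: none
Why: Fluoride attacks silicon of 4 while chloride departs (1,3-elimination), and the resulting non-stabilised carbonyl ylide 9 adds in a concerted, suprafacial [3+2] fashion across C3=C4 of 8, its CH2 terminus bonding to the β-carbon and its benzylic terminus to the α-carbon. The closest known reaction type is the CsF-triggered cycloaddition of silylmethyl chloroalkyl ethers to acrylates, fumarates and enones, combined with the anti-facial control that 5-menthyloxyfuranones exert on nitrile oxides, diazoalkanes and azomethine ylides. The oxolane ring closes by intermolecular [3+2] cycloaddition with both C–C bonds formed in one transition state, which makes the five/five ring fusion cis. C1 and C5 are set by the (S)-acetal carbon of 8, whose menthyloxy group shields its own face so that the dipole adds anti to it; C8 is set by the exo orientation of the aryl group, turned away from the lactone carbonyl and ring oxygen. The step needs regio-, face- and exo-selectivity: the first rests on the larger HOMO coefficient at the unsubstituted ylide carbon meeting the electrophilic β-carbon, the second on the menthyloxy group, and the third, the least secure, on steric avoidance of the lactone, with any C8 epimer to be removed by chromatography. The racemic centre of 4 is planarised in 9 and has no influence.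

Step 6
Reactants: 10 menthyloxy cycloadduct
Product: 11 (1S,5R,8S)-4-hydroxy-8-(3,4,5-trimethoxyphenyl)-3,7-dioxabicyclo[3.3.0]octan-2-one (both C4 anomers)
Conditions: 2 M aq. HCl, 1,4-dioxane, 60 °C; menthol recovered
Reagents that add atoms: water, O
Why: Acid-catalysed hydrolysis of the acyloxy alkyl acetal through the lactone-stabilised oxocarbenium ion should release menthol and give the pseudo acid, the acetal being more labile than the aryl oxolane ether and the ring-fusion centres untouched.

Step 7
Reactants: 12 5-bromo-1,2,3-trimethoxybenzene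
Product: 13 (3,4,5-trimethoxyphenyl)magnesium bromide (THF solution, titrated and used directly)
Conditions: Mg turnings, 1,2-dibromoethane (cat.), THF, reflux
Reagents that add atoms: magnesium, [Mg]
Why: Grignard formation by insertion of magnesium into the aryl–bromine bond is routine for this aryl bromide, and the methoxy groups are inert.

Step 8
Reactants: 11 hydroxy lactone; 13 (3,4,5-trimethoxyphenyl)magnesium bromide
Product: 15 (1S,5R,8S)-4,8-bis(3,4,5-trimethoxyphenyl)-3,7-dioxabicyclo[3.3.0]octan-2-one (both C4 epimers), via hydroxy acid 14 (not isolated)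
Conditions: 13 (3 equiv), THF, −40 °C to 0 °C; then 2 M HCl, rt
Reagents that add atoms: none
Why: In this Grignard addition to a pseudo acid the first equivalent deprotonates the lactol and opens it to the aldehyde carboxylate, a further equivalent adds to the aldehyde while the carboxylate stays inert, and acidification closes the cis hydroxy acid to the γ-lactone; the new carbinol centre is formed unselectively and is removed in step 9.

Step 9
Reactants: 15 diaryl lactone
Product: 16 (2S,3S,4R)-2-(3,4,5-trimethoxyphenyl)-4-[(3,4,5-trimethoxyphenyl)methyl]oxolane-3-carboxylic acid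
Conditions: H2 (1 atm), 10% Pd/C, EtOAc–AcOH (10:1), rt, stopped after uptake of 1 equiv
Reagents that add atoms: none
Why: Palladium-catalysed hydrogenolysis of a benzylic C–O bond is expected to cleave the lactone (a benzylic ester with a carboxylate leaving group) faster than the benzylic dialkyl ether C2–O1 of the oxolane, and it turns the carbinol carbon into CH2 without touching C2, C3 or C4.

Step 10
Reactants: 16 oxolane carboxylic acid
Product: 17 [(2S,3R,4R)-2-(3,4,5-trimethoxyphenyl)-4-[(3,4,5-trimethoxyphenyl)methyl]oxolan-3-yl]methanol (target)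
Conditions: LiAlH4 (2.5 equiv), THF, 0 °C to reflux; then H2O quench
Reagents that add atoms: none
Why: Hydride reduction of the carboxylic acid proceeds through the non-enolisable carboxylate, so C3 keeps its configuration and the ethers are untouched; the change of descriptor at C3 from S to R reflects only the changed priority of the reduced carbon.

**Compound list**

1 | 3,4,5-trimethoxybenzaldehyde | COc1cc(C=O)cc(OC)c1OC | starting material
2 | (trimethylsilyl)methanol | C[Si](C)(C)CO | starting material
3 | 3,4,5-trimethoxybenzaldehyde bis[(trimethylsilyl)methyl] acetal | COc1cc(C(OC[Si](C)(C)C)OC[Si](C)(C)C)cc(OC)c1OC | intermediate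
4 | chloro(3,4,5-trimethoxyphenyl)methyl (trimethylsilyl)methyl ether, racemic | COc1cc(C(Cl)OC[Si](C)(C)C)cc(OC)c1OC | intermediate
5 | furfural | O=Cc1ccco1 | starting material
6 | 5-hydroxyfuran-2(5H)-one, racemic | O=C1C=CC(O)O1 | intermediate
7 | (+)-menthol, (1S,2R,5S)-5-methyl-2-(propan-2-yl)cyclohexan-1-ol | C[C@H]1CC[C@@H]([C@H](C1)O)C(C)C | starting material
8 | (5S)-5-{[(1S,2R,5S)-5-methyl-2-(propan-2-yl)cyclohexyl]oxy}furan-2(5H)-one | O=C1C=C[C@@H](O[C@H]2C[C@@H](C)CC[C@@H]2C(C)C)O1 | intermediate
9 | carbonyl ylide ArCH=O(+)–CH2(−), Ar = 3,4,5-trimethoxyphenyl | COc1cc(C=[O+][CH2-])cc(OC)c1OC | intermediate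
10 | (1S,4S,5R,8S)-4-{[(1S,2R,5S)-5-methyl-2-(propan-2-yl)cyclohexyl]oxy}-8-(3,4,5-trimethoxyphenyl)-3,7-dioxabicyclo[3.3.0]octan-2-one (cis-fused, aryl exo, menthyloxy anti to the oxolane ring) | O=C1O[C@H](O[C@H]2C[C@@H](C)CC[C@@H]2C(C)C)[C@H]2CO[C@H](c3cc(OC)c(OC)c(OC)c3)[C@@H]12 | intermediate
11 | (1S,5R,8S)-4-hydroxy-8-(3,4,5-trimethoxyphenyl)-3,7-dioxabicyclo[3.3.0]octan-2-one, both C4 anomers | O=C1OC(O)[C@H]2CO[C@H](c3cc(OC)c(OC)c(OC)c3)[C@@H]12 | intermediate
12 | 5-bromo-1,2,3-trimethoxybenzene | COc1cc(Br)cc(OC)c1OC | starting material
13 | (3,4,5-trimethoxyphenyl)magnesium bromide | COc1cc([Mg]Br)cc(OC)c1OC | intermediate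
14 | (2S,3S,4R)-4-[hydroxy(3,4,5-trimethoxyphenyl)methyl]-2-(3,4,5-trimethoxyphenyl)oxolane-3-carboxylic acid, both carbinol epimers | COc1cc(C(O)[C@H]2CO[C@H](c3cc(OC)c(OC)c(OC)c3)[C@H]2C(=O)O)cc(OC)c1OC | intermediate
15 | (1S,5R,8S)-4,8-bis(3,4,5-trimethoxyphenyl)-3,7-dioxabicyclo[3.3.0]octan-2-one, both C4 epimers | O=C1OC(c3cc(OC)c(OC)c(OC)c3)[C@H]2CO[C@H](c4cc(OC)c(OC)c(OC)c4)[C@@H]12 | intermediate
16 | (2S,3S,4R)-2-(3,4,5-trimethoxyphenyl)-4-[(3,4,5-trimethoxyphenyl)methyl]oxolane-3-carboxylic acid | COc1cc(C[C@H]2CO[C@H](c3cc(OC)c(OC)c(OC)c3)[C@H]2C(=O)O)cc(OC)c1OC | intermediate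
17 | [(2S,3R,4R)-2-(3,4,5-trimethoxyphenyl)-4-[(3,4,5-trimethoxyphenyl)methyl]oxolan-3-yl]methanol | COc1cc(C[C@H]2CO[C@H](c3cc(OC)c(OC)c(OC)c3)[C@H]2CO)cc(OC)c1OC | target

**Step count and risks**

Total step count: 10. Longest linear sequence: 7 steps (steps 1, 2, 5, 6, 8, 9, 10; the furfural branch through steps 3 and 4 is equally long).

Steps most likely to fail:

1. Step 5. The exo preference at the aryl-bearing carbon may be insufficient, so that part of the material closes with the aryl group on the concave face; the ylide may also be lost by electrocyclisation to the aryl oxirane. The fallback sets out from 4 and 8 under the same cycloaddition and accepts a mixture of 10 with the endo-aryl (8R) epimer of 10 F1. This mixture is treated with BF3·OEt2 (cat.) in CH2Cl2 at 0 °C, the known acid-mediated epimerisation of 2-aryl oxolanes. Reversible ionisation of the benzylic C8–O7 bond and reclosure should move the aryl group to the convex face. Any scrambling at the acetal carbon is harmless because step 6 removes that centre. The fallback returns to the route at 10.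

2. Step 9. Hydrogenolysis may not stop at the lactone and may also open the oxolane at its benzylic C2–O1 bond. The fallback sets out from 15 and replaces catalytic hydrogenolysis by radical deoxygenation, which leaves benzylic ethers alone. LiAlH4 in THF at 0 °C with non-acidic work-up should give the diol, [(2S,3R,4R)-4-[hydroxy(3,4,5-trimethoxyphenyl)methyl]-2-(3,4,5-trimethoxyphenyl)oxolan-3-yl]methanol F2. TBSCl and imidazole in CH2Cl2 at 0 °C should silylate the primary hydroxyl selectively to the primary tert-butyldimethylsilyl ether F3. NaH, CS2 and then MeI in THF should convert the benzylic hydroxyl into the S-methyl xanthate F4. Bu3SnH and AIBN in toluene at 90 °C (Barton–McCombie deoxygenation) should give the deoxygenated silyl ether F5, and Bu4NF in THF then removes the silyl group. The fallback returns to the route at 17, bypassing 16 and step 10.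

3. Step 8. The basic Grignard reagent, needed in excess to open the lactol, may enolise the liberated aldehyde and epimerise the carbon next to it, giving a trans hydroxy acid that cannot lactonise. The fallback sets out from 11 and unmasks the aldehyde under neutral conditions first. Me3SiCHN2 in toluene–MeOH at 0 °C should trap the open form as the aldehyde ester, methyl (2S,3S,4R)-4-formyl-2-(3,4,5-trimethoxyphenyl)oxolane-3-carboxylate F6. One equivalent of 13 in THF at −78 °C should then add chemoselectively to the aldehyde and give the hydroxy ester, methyl (2S,3S,4R)-4-[hydroxy(3,4,5-trimethoxyphenyl)methyl]-2-(3,4,5-trimethoxyphenyl)oxolane-3-carboxylate F7. Its cis alkoxide closes onto the ester on warming and mild acid work-up. The fallback returns to the route at 15.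

**Further compounds**

F1 | step 5 | (1S,4S,5R,8R)-4-{[(1S,2R,5S)-5-methyl-2-(propan-2-yl)cyclohexyl]oxy}-8-(3,4,5-trimethoxyphenyl)-3,7-dioxabicyclo[3.3.0]octan-2-one (endo-aryl epimer of 10) | O=C1O[C@H](O[C@H]2C[C@@H](C)CC[C@@H]2C(C)C)[C@H]2CO[C@@H](c3cc(OC)c(OC)c(OC)c3)[C@@H]12
F2 | step 9 | [(2S,3R,4R)-4-[hydroxy(3,4,5-trimethoxyphenyl)methyl]-2-(3,4,5-trimethoxyphenyl)oxolan-3-yl]methanol, both carbinol epimers | COc1cc(C(O)[C@H]2CO[C@H](c3cc(OC)c(OC)c(OC)c3)[C@H]2CO)cc(OC)c1OC
F3 | step 9 | primary tert-butyldimethylsilyl ether of F2 | COc1cc(C(O)[C@H]2CO[C@H](c3cc(OC)c(OC)c(OC)c3)[C@H]2CO[Si](C)(C)C(C)(C)C)cc(OC)c1OC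
F4 | step 9 | O-benzylic S-methyl xanthate of F3 | COc1cc(C(OC(=S)SC)[C@H]2CO[C@H](c3cc(OC)c(OC)c(OC)c3)[C@H]2CO[Si](C)(C)C(C)(C)C)cc(OC)c1OC
F5 | step 9 | tert-butyldimethylsilyl ether of 17 | COc1cc(C[C@H]2CO[C@H](c3cc(OC)c(OC)c(OC)c3)[C@H]2CO[Si](C)(C)C(C)(C)C)cc(OC)c1OC
F6 | step 8 | methyl (2S,3S,4R)-4-formyl-2-(3,4,5-trimethoxyphenyl)oxolane-3-carboxylate | O=C[C@H]1CO[C@H](c2cc(OC)c(OC)c(OC)c2)[C@H]1C(=O)OC
F7 | step 8 | methyl (2S,3S,4R)-4-[hydroxy(3,4,5-trimethoxyphenyl)methyl]-2-(3,4,5-trimethoxyphenyl)oxolane-3-carboxylate, both carbinol epimers | COc1cc(C(O)[C@H]2CO[C@H](c3cc(OC)c(OC)c(OC)c3)[C@H]2C(=O)OC)cc(OC)c1OC
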